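Ring C is taken apart at C2–C3 and O1–C8a: the ring B aldehyde supplies C2 and O1 as its carbonyl group, and a ring A aryl methyl ketone supplies C3–C4–C4a–C8a. The key step exploits the vinylogous ester O1–C8a=C4a–C4=O of ring C: C3 is an enolate carbon, and C8a, ortho to the acyl group, carries fluoride. An enantioselective Mukaiyama aldol joins C3 to C2 and sets the (2S) centre; in the same flask fluoride unmasks the aldolate oxygen, which displaces the ring A fluoride (intramolecular SNAr). The precursors are a fluorinated, MOM-protected, prenylated enol silane and MOM-protected 2-prenylisovanillin; the single C–F bond fixes the 6-prenyl pattern.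

Key step: step 8

Assumption: the (R)-tryptophan-derived oxazaborolidinone is taken to expose the Si face of aldehyde 13 (the face that leads to 2S); if the sense of induction proves to be the reverse, the (S)-tryptophan-derived antipode is used. MOM = methoxymethyl.

Step 1
Reactants: 1 5-fluorobenzene-1,3-diol
Product: 2 5-fluoro-2-iodobenzene-1,3-diol
Conditions: I2, NaHCO3, H2O, 0 °C to rt
Reagents that add atoms: iodine, II
Why: Electrophilic aromatic iodination of the resorcinolate under bicarbonate buffering should occur at C2, ortho to both hydroxyls and para to fluorine, as in the standard preparation of 2-iodoresorcinol, which fixes the later prenyl position by symmetry.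

Step 2
Reactants: 2 5-fluoro-2-iodobenzene-1,3-diol
Product: 3 5-fluoro-2-iodo-1,3-bis(methoxymethoxy)benzene
Conditions: MOMCl, iPr2NEt, CH2Cl2, 0 °C to rt
Reagents that add atoms: chloromethyl methyl ether, COCCl
Why: O-alkylation of both phenols with the reactive α-chloro ether (Williamson-type etherification) should give base-stable acetals that later act as ortho-directing groups.

Step 3
Reactants: 3 5-fluoro-2-iodo-1,3-bis(methoxymethoxy)benzene
Product: 5 5-fluoro-1,3-bis(methoxymethoxy)-2-(3-methylbut-2-en-1-yl)benzene, via aryllithium 4 (not isolated)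
Conditions: n-BuLi, THF, −78 °C; then CuI (10 mol %), prenyl bromide, −78 to 0 °C
Reagents that add atoms: 1-bromo-3-methylbut-2-ene, CC(C)=CCBr
Why: Iodine–lithium exchange outruns any deprotonation at −78 °C, and the doubly chelated aryllithium should be allylated at the primary carbon of prenyl bromide (copper-assisted SN2 coupling), the standard entry to 2-prenyl resorcinol ethers.

Step 4
Reactants: 5 5-fluoro-1,3-bis(methoxymethoxy)-2-(3-methylbut-2-en-1-yl)benzene
Product: 8 1-[6-fluoro-2,4-bis(methoxymethoxy)-3-(3-methylbut-2-en-1-yl)phenyl]ethan-1-one, via aryllithium 6 (not isolated), via lithium hemiaminal alkoxide 7 (not isolated)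
Conditions: n-BuLi, THF, −78 °C; then MeC(O)N(OMe)Me, −78 °C; then NH4Cl (aq)
Reagents that add atoms: N-methoxy-N-methylacetamide, CC(=O)N(C)OC
Why: Directed ortho-metalation should remove one of the two symmetry-equivalent ring hydrogens flanked by F and OMOM, and the aryllithium, kept at −78 °C to prevent LiF loss, is acylated in a Weinreb ketone synthesis whose chelated tetrahedral intermediate releases the methyl ketone only on quench.

Step 5
Reactants: 8 1-[6-fluoro-2,4-bis(methoxymethoxy)-3-(3-methylbut-2-en-1-yl)phenyl]ethan-1-one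
Product: 10 ({1-[6-fluoro-2,4-bis(methoxymethoxy)-3-(3-methylbut-2-en-1-yl)phenyl]ethenyl}oxy)trimethylsilane, via lithium enolate 9 (not isolated)
Conditions: LiN(iPr)2, THF, −78 °C; then Me3SiCl, −78 to 0 °C; non-aqueous work-up
Reagents that add atoms: chlorotrimethylsilane, C[Si](C)(C)Cl
Why: Kinetic deprotonation of the only enolisable position (the acetyl methyl of the hindered ketone) and O-silylation of the lithium enolate should give the enol silane without touching the MOM acetals.

Step 6
Reactants: 11 2-bromo-3-hydroxy-4-methoxybenzaldehyde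
Product: 12 2-bromo-4-methoxy-3-(methoxymethoxy)benzaldehyde
Conditions: MOMCl, iPr2NEt, CH2Cl2, 0 °C to rt
Reagents that add atoms: chloromethyl methyl ether, COCCl
Why: O-alkylation of the single phenol (Williamson-type etherification) should proceed without affecting the aldehyde or the aryl bromide.

Step 7
Reactants: 12 2-bromo-4-methoxy-3-(methoxymethoxy)benzaldehyde
Product: 13 4-methoxy-3-(methoxymethoxy)-2-(3-methylbut-2-en-1-yl)benzaldehyde
Conditions: prenylboronic acid pinacol ester, [1,3-bis(2,6-di(pentan-3-yl)phenyl)imidazol-2-ylidene](3-chloropyridine)PdCl2 (2 mol %), K3PO4 (aq), THF, 60 °C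
Reagents that add atoms: 4,4,5,5-tetramethyl-2-(3-methylbut-2-en-1-yl)-1,3,2-dioxaborolane, CC(C)=CCB1OC(C)(C)C(C)(C)O1
Why: Suzuki–Miyaura coupling with a very bulky N-heterocyclic carbene ligand should tolerate the two ortho substituents and favour reductive elimination at the unsubstituted allyl terminus, giving the linear prenyl arene.

Step 8
Reactants: 10 ({1-[6-fluoro-2,4-bis(methoxymethoxy)-3-(3-methylbut-2-en-1-yl)phenyl]ethenyl}oxy)trimethylsilane; 13 4-methoxy-3-(methoxymethoxy)-2-(3-methylbut-2-en-1-yl)benzaldehyde
Product: 15 (2S)-2-[4-methoxy-3-(methoxymethoxy)-2-(3-methylbut-2-en-1-yl)phenyl]-5,7-bis(methoxymethoxy)-6-(3-methylbut-2-en-1-yl)-2,3-dihydro-4H-chromen-4-one, via silyl aldol 14 (not isolated)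
Conditions: (R)-2-butyl-4-(1H-indol-3-ylmethyl)-3-(4-methylphenylsulfonyl)-1,3,2-oxazaborolidin-5-one (20 mol %), EtCN, −78 °C; then CsF, DMF, −40 to 20 °C, same flask
Reagents that add atoms: none
Why: The boron Lewis acid activates aldehyde 13 and the CH2 terminus of enol silane 10 adds to its Si face through an open transition state, forming C2–C3 and, after silyl transfer, the (S)-silyl aldol 14; CsF then cleaves the O–Si bond and the alkoxide O1 attacks C8a, ortho to the C4 ketone, expelling fluoride through a Meisenheimer-type enolate (addition–elimination), which forms O1–C8a. The closest known reaction types are the oxazaborolidinone-catalysed Mukaiyama aldol of aryl methyl ketone enol silanes with aryl aldehydes and the alkoxide SNAr closure of ortho-fluoroaryl β-hydroxy ketones to chroman-4-ones. Ring C closes as a six-membered ring by attack of O1 on C8a, 6-endo-trig with respect to the C8a=C4a–C4=O unit that takes up the charge. The only new stereocentre, C2, is set by the catalyst in the aldol event and is retained in the ring closure because the C2–O1 bond is never broken. The step needs enantiofacial control, secured by the chiral catalyst, and ring closure faster than retro-aldol cleavage or E1cB loss of the β-oxygen, which is favoured by the intramolecular six-membered transition state, the ortho-acyl activation, fluoride as nucleofuge, the position of both OMOM groups meta to C8a and the cold aprotic medium. Regiochemistry is not an issue because ring A carries a single C–F bond, so only the 6-prenyl chromanone can form.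

Step 9
Reactants: 15 (2S)-2-[4-methoxy-3-(methoxymethoxy)-2-(3-methylbut-2-en-1-yl)phenyl]-5,7-bis(methoxymethoxy)-6-(3-methylbut-2-en-1-yl)-2,3-dihydro-4H-chromen-4-one
Product: 16 (2S)-5,7-dihydroxy-2-[3-hydroxy-4-methoxy-2-(3-methylbut-2-en-1-yl)phenyl]-6-(3-methylbut-2-en-1-yl)-2,3-dihydro-4H-chromen-4-one
Conditions: HCl (3 M aq), MeOH, 40 °C
Reagents that add atoms: none
Why: Acid-catalysed acetal exchange with methanol should remove all three MOM groups under conditions mild enough to leave the prenyl groups uncyclised and the C2 centre, which is not involved, unchanged.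

Compound list
1 | 5-fluorobenzene-1,3-diol (5-fluororesorcinol) | Oc1cc(F)cc(O)c1 | starting material
2 | 5-fluoro-2-iodobenzene-1,3-diol | Oc1cc(F)cc(O)c1I | intermediate
3 | 5-fluoro-2-iodo-1,3-bis(methoxymethoxy)benzene | COCOc1cc(F)cc(OCOC)c1I | intermediate
4 | [4-fluoro-2,6-bis(methoxymethoxy)phenyl]lithium | COCOc1cc(F)cc(OCOC)c1[Li] | intermediate
5 | 5-fluoro-1,3-bis(methoxymethoxy)-2-(3-methylbut-2-en-1-yl)benzene | COCOc1cc(F)cc(OCOC)c1CC=C(C)C | intermediate
6 | [6-fluoro-2,4-bis(methoxymethoxy)-3-(3-methylbut-2-en-1-yl)phenyl]lithium | COCOc1cc(F)c([Li])c(OCOC)c1CC=C(C)C | intermediate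
7 | lithium 1-[6-fluoro-2,4-bis(methoxymethoxy)-3-(3-methylbut-2-en-1-yl)phenyl]-1-[methoxy(methyl)amino]ethan-1-olate | COCOc1cc(F)c(C(C)(O[Li])N(C)OC)c(OCOC)c1CC=C(C)C | intermediate
8 | 1-[6-fluoro-2,4-bis(methoxymethoxy)-3-(3-methylbut-2-en-1-yl)phenyl]ethan-1-one | COCOc1cc(F)c(C(C)=O)c(OCOC)c1CC=C(C)C | intermediate
9 | lithium 1-[6-fluoro-2,4-bis(methoxymethoxy)-3-(3-methylbut-2-en-1-yl)phenyl]ethen-1-olate | COCOc1cc(F)c(C(=C)O[Li])c(OCOC)c1CC=C(C)C | intermediate
10 | ({1-[6-fluoro-2,4-bis(methoxymethoxy)-3-(3-methylbut-2-en-1-yl)phenyl]ethenyl}oxy)trimethylsilane | COCOc1cc(F)c(C(=C)O[Si](C)(C)C)c(OCOC)c1CC=C(C)C | intermediate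
11 | 2-bromo-3-hydroxy-4-methoxybenzaldehyde (2-bromoisovanillin) | COc1ccc(C=O)c(Br)c1O | starting material
12 | 2-bromo-4-methoxy-3-(methoxymethoxy)benzaldehyde | COCOc1c(OC)ccc(C=O)c1Br | intermediate
13 | 4-methoxy-3-(methoxymethoxy)-2-(3-methylbut-2-en-1-yl)benzaldehyde | COCOc1c(OC)ccc(C=O)c1CC=C(C)C | intermediate
14 | (3S)-1-[6-fluoro-2,4-bis(methoxymethoxy)-3-(3-methylbut-2-en-1-yl)phenyl]-3-[4-methoxy-3-(methoxymethoxy)-2-(3-methylbut-2-en-1-yl)phenyl]-3-(trimethylsilyloxy)propan-1-one | COc1ccc([C@@H](O[Si](C)(C)C)CC(=O)c2c(F)cc(OCOC)c(CC=C(C)C)c2OCOC)c(CC=C(C)C)c1OCOC | intermediate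
15 | (2S)-2-[4-methoxy-3-(methoxymethoxy)-2-(3-methylbut-2-en-1-yl)phenyl]-5,7-bis(methoxymethoxy)-6-(3-methylbut-2-en-1-yl)-2,3-dihydro-4H-chromen-4-one | COc1ccc([C@@H]2CC(=O)c3c(cc(OCOC)c(CC=C(C)C)c3OCOC)O2)c(CC=C(C)C)c1OCOC | intermediate
16 | (2S)-5,7-dihydroxy-2-[3-hydroxy-4-methoxy-2-(3-methylbut-2-en-1-yl)phenyl]-6-(3-methylbut-2-en-1-yl)-2,3-dihydro-4H-chromen-4-one (CNP0306216.1) | COc1ccc([C@@H]2CC(=O)c3c(cc(O)c(CC=C(C)C)c3O)O2)c(CC=C(C)C)c1O | target

Total step count: 9
Longest linear sequence: 7 steps (steps 1, 2, 3, 4, 5, 8 and 9)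

Steps most likely to fail

Step 8. The aldol may be slow or poorly face-selective with the hindered, electron-rich aldehyde. Once the alkoxide is set free, retro-aldol cleavage or β-elimination may compete with ring closure and erode enantiopurity and yield. The fallback sets out from ketone 8 and aldehyde 13 and separates the two bond formations. Enolisation of 8 with (+)-Ipc2BCl and Et3N in Et2O at 0 °C is followed by addition of 13 at −78 °C and buffered H2O2 work-up. This is a stoichiometric chiral boron aldol; (+)-Ipc2BCl is the enantiomer taken to give Si-face attack for methyl ketones, and (−)-Ipc2BCl is used otherwise. It should give the isolated (S)-β-hydroxy ketone F1. F1 is then closed in a separate operation with NaH in THF/DMF at 0 °C (intramolecular SNAr with a sodium counter-ion, which holds the aldolate more tightly), and the route is rejoined at 15.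

Step 7. Allyl transfer through the substituted terminus (reverse prenyl product), slow coupling at the doubly ortho-substituted bromide, or protodeboronation of the allylboronate may spoil the coupling. The fallback sets out from 12 and replaces the cross-coupling by organolithium chemistry. Acetalisation with HC(OMe)3 and catalytic pyridinium p-toluenesulfonate in MeOH should give the dimethyl acetal F2. Bromine–lithium exchange (n-BuLi, THF, −78 °C) and CuI-catalysed alkylation with prenyl bromide, as in step 3, should give the prenylated acetal F3. Brief hydrolysis with pyridinium p-toluenesulfonate in acetone/water, which leaves the aryl MOM ether intact, returns to 13.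

Step 4. Loss of LiF from the ortho-fluoro aryllithium on local warming, or proton transfer from the acetyl group of the amide instead of acyl transfer, may return arene 5 or give aryne-derived material. The fallback sets out from 5 through the same aryllithium 6, which is trapped at −78 °C with acetaldehyde, a faster electrophile, to give after NH4Cl quench the racemic secondary benzylic alcohol F4. Oxidation of F4 with Dess–Martin periodinane in CH2Cl2 returns to 8.

Further compounds
F1 | step 8 | (3S)-1-[6-fluoro-2,4-bis(methoxymethoxy)-3-(3-methylbut-2-en-1-yl)phenyl]-3-hydroxy-3-[4-methoxy-3-(methoxymethoxy)-2-(3-methylbut-2-en-1-yl)phenyl]propan-1-one | COc1ccc([C@@H](O)CC(=O)c2c(F)cc(OCOC)c(CC=C(C)C)c2OCOC)c(CC=C(C)C)c1OCOC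
F2 | step 7 | 2-bromo-1-(dimethoxymethyl)-4-methoxy-3-(methoxymethoxy)benzene | COCOc1c(OC)ccc(C(OC)OC)c1Br
F3 | step 7 | 1-(dimethoxymethyl)-4-methoxy-3-(methoxymethoxy)-2-(3-methylbut-2-en-1-yl)benzene | COCOc1c(OC)ccc(C(OC)OC)c1CC=C(C)C
F4 | step 4 | 1-[6-fluoro-2,4-bis(methoxymethoxy)-3-(3-methylbut-2-en-1-yl)phenyl]ethan-1-ol (racemic) | COCOc1cc(F)c(C(C)O)c(OCOC)c1CC=C(C)C
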